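**Retrosynthetic overview**
1. Target 11 comes from 2,2'-bipyrrole 9 by exhaustive electrophilic bromination (six C–Br bonds, last step).
2. 9 comes from 2,2'-bifuran 5 by exchanging both ring oxygens for NH. This key step forms four C–N bonds and leaves the C8 backbone and the 2,2' C–C bond untouched.
3. 5 comes from furan 1 and 2-bromofuran 2 by C2-lithiation, zincation and palladium-catalysed cross-coupling.
4. Ring order: the two furan rings are bought intact and joined, then ring A and ring B are re-formed in one pot as pyrroles, then brominated.

Assumption: the target has no stereocentre and no configurationally stable axis, so it is achiral; "single enantiomer" is taken to mean the compound as drawn, and no stereocontrol is needed.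

**Step 1**
Reactants: 1 furan; 2 2-bromofuran
Product: 5 2,2'-bifuran, via furan-2-yllithium 3 (not isolated), via (furan-2-yl)zinc bromide 4 (not isolated)
Conditions: 1 (1.2 equiv), n-BuLi (1.1 equiv), THF, −78 → 0 °C, 1 h; ZnBr2 (1.15 equiv), 0 °C → rt, 30 min; then 2 (1.0 equiv), Pd(PPh3)4 (3 mol %), 50 °C, 6 h
Reagents that add atoms: none
Why: Furan is deprotonated selectively at C2, transmetalation to zinc gives a mild nucleophile, and Pd(PPh3)4 (zerovalent palladium) inserts into the C–Br bond of 2, transmetalates with 4 and reductively eliminates the biaryl in a Negishi cross-coupling, in which homocoupling of either partner would give the same product.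

**Step 2**
Reactants: 5 2,2'-bifuran
Product: 9 1H,1'H-2,2'-bipyrrole, via 1-(furan-2-yl)-4-iminobutan-1-one 6 (not isolated), via 2-(furan-2-yl)-1H-pyrrole 7 (not isolated), via 4-imino-1-(1H-pyrrol-2-yl)butan-1-one 8 (not isolated)
Conditions: H2NCO2NH4 (5 equiv), 3,6-di-tert-butyl-9-mesityl-10-phenylacridinium tetrafluoroborate (5 mol %), MeCN/H2O 10:1 (0.05 M), degassed, Ar, sealed tube, 456 nm LEDs, 25 °C, 24 h; then 50 °C, 2 h
Reagents that add atoms: ammonium carbamate, NC(=O)[O-].[NH4+]
Why: Proposed new method: a twofold photocatalytic O-to-N atom exchange with free ammonia released from the carbamate, in which the excited acridinium (about +2.0 V vs SCE) oxidises electron-rich 5 (about +1.3 V) to its radical cation, NH3 adds at the unhindered terminal C5, the aminal radical opens by C–O cleavage to a carbonyl-stabilised radical that the acridine radical reduces (redox-neutral overall), proton transfer gives keto-imine 6, and Paal–Knorr cyclodehydration closes ring A to give 7, after which the same cycle converts the remaining furan ring through 8 into ring B (NH3 attack on the pyrrole ring only regenerates it); the closest known reaction types are the acridinium-photocatalysed furan-to-pyrrole swap of mono-furans with primary amines and arene radical-cation amination with ammonium carbamate, and the twofold exchange on a 2,2'-bifuran to an N-unsubstituted bipyrrole has not been shown.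

**Step 3**
Reactants: 9 1H,1'H-2,2'-bipyrrole
Product: 11 3,3',4,4',5,5'-hexabromo-1H,1'H-2,2'-bipyrrole, via 5,5'-dibromo-1H,1'H-2,2'-bipyrrole 10 (not isolated)
Conditions: N-bromosuccinimide (6.2 equiv), THF, −78 → 0 °C, dark, Ar; aq. Na2S2O3 work-up
Reagents that add atoms: N-bromosuccinimide, O=C1CCC(=O)N1Br
Why: Every free ring carbon of 9 is strongly activated toward electrophilic aromatic substitution, so N-bromosuccinimide brominates the two α positions first (10) and then the four β positions at low temperature without a catalyst, as in the exhaustive bromination of pyrrole to tetrabromopyrrole.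

**Compound list**
1 | furan | c1ccoc1 | starting material
2 | 2-bromofuran | Brc1ccco1 | starting material
3 | furan-2-yllithium | [Li]c1ccco1 | intermediate
4 | (furan-2-yl)zinc bromide | Br[Zn]c1ccco1 | intermediate
5 | 2,2'-bifuran | c1coc(c1)-c1ccco1 | intermediate
6 | 1-(furan-2-yl)-4-iminobutan-1-one | N=CCCC(=O)c1ccco1 | intermediate
7 | 2-(furan-2-yl)-1H-pyrrole | c1coc(c1)-c1ccc[nH]1 | intermediate
8 | 4-imino-1-(1H-pyrrol-2-yl)butan-1-one | N=CCCC(=O)c1ccc[nH]1 | intermediate
9 | 1H,1'H-2,2'-bipyrrole | c1c[nH]c(c1)-c1ccc[nH]1 | intermediate
10 | 5,5'-dibromo-1H,1'H-2,2'-bipyrrole | Brc1ccc([nH]1)-c1ccc(Br)[nH]1 | intermediate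
11 | 3,3',4,4',5,5'-hexabromo-1H,1'H-2,2'-bipyrrole | Brc1[nH]c(-c2[nH]c(Br)c(Br)c2Br)c(Br)c1Br | target

**Total step count:** 3. **Longest linear sequence:** 3.

**Steps most likely to fail, with fallbacks**

Step 2 (the proposed new step) is the most likely to fail. The bifuran radical cation may oligomerise faster than NH3 traps it. Product 9 is more easily oxidised than 5 and may quench the photocatalyst or degrade. The reaction may also stall at 7. The fallback uses known chemistry only; it sets out from furan 1 and comes back at 9. The O-to-N exchange is done on the monomer: furan and NH3 are passed over γ-Al2O3 at about 400 °C (Yur'ev reaction) to give 1H-pyrrole F1, which is also a commodity chemical. Two molecules of F1, with F1 used in excess, are then joined at C2 by oxidative homocoupling with PhI(OCOCF3)2 (trivalent iodine) and Me3SiBr in CH2Cl2 at −78 °C to give 9. The C–N bonds are thus made before the 2,2' C–C bond instead of after it.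

Step 3 may fail because the N-unsubstituted, very electron-rich 9 can be oxidised or oligomerised by the brominating agent before substitution is complete, and the polybrominated NH-pyrroles are light- and acid-sensitive. The fallback sets out from 9 and comes back at 11, and changes the approach to a protecting-group route. Treatment of 9 with NaH and Me3SiCH2CH2OCH2Cl in DMF at 0 °C gives 1,1'-bis{[2-(trimethylsilyl)ethoxy]methyl}-1H,1'H-2,2'-bipyrrole F2. This N-alkyl-type bipyrrole is brominated with N-bromosuccinimide (6.2 equiv) in THF, −78 °C → rt, to the stable, chromatographable 3,3',4,4',5,5'-hexabromo-1,1'-bis{[2-(trimethylsilyl)ethoxy]methyl}-1H,1'H-2,2'-bipyrrole F3. Bu4NF in THF at 50 °C then removes both N-substituents, helped by the good leaving-group ability of the hexabromo-pyrrolide, and gives 11.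

Step 1 may give only a moderate yield: 2-bromofuran 2 darkens and polymerises on storage, the zincation is moisture-sensitive, and 5 is volatile and air-sensitive. The fallback sets out from furan 1 and comes back at 5. It replaces the palladium-catalysed coupling of a nucleophile with a halide by the oxidative homocoupling of one isolable nucleophile, so neither 2 nor palladium is needed. Furan is lithiated as before to 3, which is quenched with B(OMe)3 in THF at −78 °C → rt and then with aq. HCl to give furan-2-ylboronic acid F4. Two molecules of F4 are then joined with CuCl (10 mol %) in MeOH under air at rt to give 5.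

**Further compounds**
F1 | step 2 | 1H-pyrrole | c1cc[nH]c1
F2 | step 3 | 1,1'-bis{[2-(trimethylsilyl)ethoxy]methyl}-1H,1'H-2,2'-bipyrrole | C[Si](C)(C)CCOCn1cccc1-c1cccn1COCC[Si](C)(C)C
F3 | step 3 | 3,3',4,4',5,5'-hexabromo-1,1'-bis{[2-(trimethylsilyl)ethoxy]methyl}-1H,1'H-2,2'-bipyrrole | C[Si](C)(C)CCOCn1c(Br)c(Br)c(Br)c1-c1c(Br)c(Br)c(Br)n1COCC[Si](C)(C)C
F4 | step 1 | furan-2-ylboronic acid | OB(O)c1ccco1
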